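**Retrosynthetic overview**
1. Locants used below: C5 = CH(isopropenyl), C6 = CH–O(lactone), C7 = ring-fusion CH, C8 = CH–O(ester), C9 = CH2, C10 = C(Me)(vinyl), C11 = C(Me)(OAc), C12 = lactone C=O. The C8 ester and C11 acetate go on last; the C11 quaternary centre comes from convex-face C-methylation of an α-(MOM-oxy) lactone enolate.
2. Key disconnection C7–C8: a SmI2 ketyl (aldehyde carbon C8 made nucleophilic) adds 6-exo to the β-carbon C7 of a 3-alkoxybutenolide, closing the carbocycle onto the lactone and setting C7 and C8.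
3. The butenolide comes from an acylpyruvate (oxalate Claisen condensation of a methyl ketone); C6 is set by Felkin–Anh reduction.
4. C5/C10 come from an enantioselective Ireland–Claisen rearrangement of the 3-methylbut-3-enoate of (Z)-3-methylpent-2-en-4-yn-1-ol; the ethynyl group is the masked C9H2–C8HO.
5. Ring order: γ-lactone (butenolide) first, cyclohexane second.

Assumption: the (S,S)-boron controller in step 2 gives the (2R,3S)-acid 5; if the sense of induction is the opposite, the (R,R)-controller is used with no other change.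

**Route**

Step 1
Reactants: 1 (Z)-3-methylpent-2-en-4-yn-1-ol; 2 3-methylbut-3-enoic acid
Product: 3 (2Z)-3-methylpent-2-en-4-yn-1-yl 3-methylbut-3-enoate
Conditions: DCC, DMAP (5 mol %), CH2Cl2, 0 °C
Reagents that add atoms: none
Why: Steglich esterification of a primary allylic alcohol, run cold with little DMAP so the β,γ-double bond of the acyl part does not move into conjugation; no stereocentre is formed.

Step 2
Reactants: 3 (2Z)-3-methylpent-2-en-4-yn-1-yl 3-methylbut-3-enoate
Product: 5 (2R,3S)-3-ethynyl-3-methyl-2-(prop-1-en-2-yl)pent-4-enoic acid, via boron ketene acetal 4 (not isolated)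
Conditions: (S,S)-2-bromo-1,3-bis[3,5-bis(trifluoromethyl)phenylsulfonyl]-4,5-diphenyl-1,3,2-diazaborolidine (1.2 equiv, from the bis-sulfonamide and BBr3), Et3N, PhMe–hexane, −78 °C, then −20 to 4 °C; H2O
Reagents that add atoms: none
Why: Enantioselective Ireland–Claisen rearrangement through a chair transition state, in which the E(O)-boron enolate (isopropenyl pseudo-axial) and the Z-alkene (ethynyl pseudo-axial) fix the C5/C10 relative configuration (isopropenyl and vinyl anti along C6–C5–C10–C9) and the C2-symmetric sulfonamidoborane blocks one enolate face to set the absolute configuration.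

Step 3
Reactants: 5 (2R,3S)-3-ethynyl-3-methyl-2-(prop-1-en-2-yl)pent-4-enoic acid
Product: 7 (3R,4S)-4-ethynyl-4-methyl-3-(prop-1-en-2-yl)hex-5-en-2-one, via trilithium adduct 6 (not isolated)
Conditions: MeLi (3.3 equiv), Et2O, 0 °C to rt; H2O
Reagents that add atoms: methyllithium, C[Li]
Why: Organolithium addition to a lithium carboxylate gives a gem-diolate that only collapses to the methyl ketone on work-up, so there is no over-addition (two further equivalents are used up by CO2H and C≡C–H); the stereocentres are not touched.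

Step 4
Reactants: 7 (3R,4S)-4-ethynyl-4-methyl-3-(prop-1-en-2-yl)hex-5-en-2-one
Product: 9 methyl (2Z,5R,6S)-6-ethynyl-2-hydroxy-6-methyl-4-oxo-5-(prop-1-en-2-yl)octa-2,7-dienoate, via lithium enolate 8 (not isolated)
Conditions: LiHMDS (2.2 equiv), THF, −78 °C; (CO2Me)2, −78 to −20 °C; 1 M HCl
Reagents that add atoms: dimethyl oxalate, COC(=O)C(=O)OC
Why: Crossed Claisen condensation of the kinetic methyl-side enolate with non-enolisable dimethyl oxalate, the product being held as its diketonate so that C5 is not epimerised; this brings in C11 and C12.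

Step 5
Reactants: 9 methyl (2Z,5R,6S)-6-ethynyl-2-hydroxy-6-methyl-4-oxo-5-(prop-1-en-2-yl)octa-2,7-dienoate
Product: 12 (5R)-5-[(1R,2S)-2-ethynyl-2-methyl-1-(prop-1-en-2-yl)but-3-en-1-yl]-3-hydroxyfuran-2(5H)-one, via silyl enol ether 10 (not isolated), via lithium alkoxide 11 (not isolated)
Conditions: TMSCl, Et3N, THF, 0 °C; L-Selectride, −78 °C; 2 M HCl, rt
Reagents that add atoms: none
Why: Transient O-silylation of the enolised α-keto group leaves only the C6 ketone open to Felkin–Anh 1,2-reduction (hydride anti to the quaternary C10, which sets C6 as R), and acid then frees the α-keto ester, which lactonises to the 3-hydroxybutenolide whatever the enol ether geometry.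

Step 6
Reactants: 12 (5R)-5-[(1R,2S)-2-ethynyl-2-methyl-1-(prop-1-en-2-yl)but-3-en-1-yl]-3-hydroxyfuran-2(5H)-one
Product: 13 (5R)-5-[(1R,2S)-2-ethynyl-2-methyl-1-(prop-1-en-2-yl)but-3-en-1-yl]-3-(methoxymethoxy)furan-2(5H)-one
Conditions: MOMCl, i-Pr2NEt, CH2Cl2, 0 °C
Reagents that add atoms: chloromethyl methyl ether, COCCl
Why: O-alkylation (Williamson-type etherification) of the acidic enol with a hard electrophile gives a non-migrating protecting group on the future C11 oxygen.

Step 7
Reactants: 13 (5R)-5-[(1R,2S)-2-ethynyl-2-methyl-1-(prop-1-en-2-yl)but-3-en-1-yl]-3-(methoxymethoxy)furan-2(5H)-one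
Product: 14 (3S,4R)-3-ethenyl-4-[(2R)-4-(methoxymethoxy)-5-oxo-2,5-dihydrofuran-2-yl]-3,5-dimethylhex-5-enal
Conditions: CpRu(MeCN)3PF6 (5 mol %), 5,5′-bis(trifluoromethyl)-2,2′-bipyridine (5 mol %), H2O, NMP, 25–50 °C
Reagents that add atoms: water, O
Why: Ru-catalysed anti-Markovnikov hydration of the terminal alkyne via a ruthenium vinylidene gives the aldehyde under neutral conditions and leaves the three alkenes and the enol ether alone.

Step 8
Reactants: 14 (3S,4R)-3-ethenyl-4-[(2R)-4-(methoxymethoxy)-5-oxo-2,5-dihydrofuran-2-yl]-3,5-dimethylhex-5-enal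
Product: 17 (3aS,4R,6S,7R,7aR)-6-ethenyl-4-hydroxy-3-(methoxymethoxy)-6-methyl-7-(prop-1-en-2-yl)hexahydro-1-benzofuran-2(3H)-one (C3 epimers), via samarium ketyl 15 (not isolated), via samarium enolate 16 (not isolated)
Conditions: SmI2 (2.5 equiv), t-BuOH, THF, −78 °C
Reagents that add atoms: none
Why: SmI2 ketyl–olefin reductive cyclisation (6-exo-trig), in which the aldehyde carbon becomes a nucleophilic ketyl and attacks the electrophilic β-carbon of the butenolide; the tether through C6 forces attack on the lactone face syn to C5 (cis ring fusion, C7), and the O–Sm group sits equatorial, away from the axial vinyl and axial lactone oxygen (C8 trans to C7–C11).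

Step 9
Reactants: 17 (3aS,4R,6S,7R,7aR)-6-ethenyl-4-hydroxy-3-(methoxymethoxy)-6-methyl-7-(prop-1-en-2-yl)hexahydro-1-benzofuran-2(3H)-one
Product: 19 (3S,3aS,4R,6S,7R,7aR)-6-ethenyl-4-hydroxy-3-(methoxymethoxy)-3,6-dimethyl-7-(prop-1-en-2-yl)hexahydro-1-benzofuran-2(3H)-one, via dilithium alkoxide enolate 18 (not isolated)
Conditions: LDA (2.3 equiv), THF, −78 °C (inverse addition); MeI, DMPU, −78 to −40 °C; H2O
Reagents that add atoms: iodomethane, CI
Why: Enolate C-alkylation of the alkoxide/lactone-enolate dianion, with MeI approaching the open convex face of the cis-fused bicycle (anti to C8 and its oxygen), so CH3 ends cis to H-7 and the OMOM group lies on the concave face (C11 S).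

Step 10
Reactants: 19 (3S,3aS,4R,6S,7R,7aR)-6-ethenyl-4-hydroxy-3-(methoxymethoxy)-3,6-dimethyl-7-(prop-1-en-2-yl)hexahydro-1-benzofuran-2(3H)-one; 2 3-methylbut-3-enoic acid
Product: 20 (3S,3aS,4R,6S,7R,7aR)-6-ethenyl-3-(methoxymethoxy)-3,6-dimethyl-2-oxo-7-(prop-1-en-2-yl)octahydro-1-benzofuran-4-yl 3-methylbut-3-enoate
Conditions: DCC, DMAP (10 mol %), CH2Cl2, 0 °C to rt
Reagents that add atoms: none
Why: Steglich esterification of the only free (secondary, equatorial) hydroxyl, with retention at C8 and no free OH left to translactonise.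

Step 11
Reactants: 20 (3S,3aS,4R,6S,7R,7aR)-6-ethenyl-3-(methoxymethoxy)-3,6-dimethyl-2-oxo-7-(prop-1-en-2-yl)octahydro-1-benzofuran-4-yl 3-methylbut-3-enoate
Product: 21 (3S,3aS,4R,6S,7R,7aR)-6-ethenyl-3-hydroxy-3,6-dimethyl-2-oxo-7-(prop-1-en-2-yl)octahydro-1-benzofuran-4-yl 3-methylbut-3-enoate
Conditions: ZnBr2, n-PrSH, CH2Cl2, 0 °C, 10 min
Reagents that add atoms: none
Why: Lewis acid/thiol cleavage of the MOM acetal (the oxocarbenium is taken by the thiol) breaks only the O–CH2 bond, so C11 keeps its configuration and the esters and alkenes survive.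

Step 12
Reactants: 21 (3S,3aS,4R,6S,7R,7aR)-6-ethenyl-3-hydroxy-3,6-dimethyl-2-oxo-7-(prop-1-en-2-yl)octahydro-1-benzofuran-4-yl 3-methylbut-3-enoate
Product: 22 (3S,3aS,4R,6S,7R,7aR)-3-acetoxy-6-ethenyl-3,6-dimethyl-2-oxo-7-(prop-1-en-2-yl)octahydro-1-benzofuran-4-yl 3-methylbut-3-enoate
Conditions: Ac2O, Sc(OTf)3 (2 mol %), MeCN, −20 °C
Reagents that add atoms: acetic anhydride, CC(=O)OC(C)=O
Why: Lewis-acid-catalysed acetylation of the hindered tertiary alcohol at oxygen (retention at C11), under non-basic conditions that do not move the β,γ-double bond of the C8 ester.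

**Compound list**
1 | (Z)-3-methylpent-2-en-4-yn-1-ol | OC/C=C(/C)C#C | starting material
2 | 3-methylbut-3-enoic acid | C=C(C)CC(=O)O | starting material
3 | (2Z)-3-methylpent-2-en-4-yn-1-yl 3-methylbut-3-enoate | C=C(C)CC(=O)OC/C=C(/C)C#C | intermediate
4 | (S,S)-diazaborolidinyl ketene acetal of 3, E(O)-enolate (not isolated) | C=C(C)/C=C(\OC/C=C(/C)C#C)OB1N(S(=O)(=O)c2cc(cc(c2)C(F)(F)F)C(F)(F)F)[C@@H](c2ccccc2)[C@H](c2ccccc2)N1S(=O)(=O)c3cc(cc(c3)C(F)(F)F)C(F)(F)F | intermediate
5 | (2R,3S)-3-ethynyl-3-methyl-2-(prop-1-en-2-yl)pent-4-enoic acid | C=C[C@](C)(C#C)[C@@H](C(=C)C)C(=O)O | intermediate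
6 | trilithium adduct: lithium acetylide / dilithium gem-diolate from 5 and MeLi (not isolated) | C=C[C@](C)(C#C[Li])[C@@H](C(=C)C)C(C)(O[Li])O[Li] | intermediate
7 | (3R,4S)-4-ethynyl-4-methyl-3-(prop-1-en-2-yl)hex-5-en-2-one | C=C[C@](C)(C#C)[C@@H](C(=C)C)C(C)=O | intermediate
8 | lithium enolate of 7, methyl side (not isolated) | C=C[C@](C)(C#C)[C@@H](C(=C)C)C(=C)O[Li] | intermediate
9 | methyl (2Z,5R,6S)-6-ethynyl-2-hydroxy-6-methyl-4-oxo-5-(prop-1-en-2-yl)octa-2,7-dienoate (enol form of the 2,4-dioxo ester) | C=C[C@](C)(C#C)[C@@H](C(=C)C)C(=O)/C=C(\O)C(=O)OC | intermediate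
10 | methyl (2Z,5R,6S)-6-ethynyl-6-methyl-4-oxo-5-(prop-1-en-2-yl)-2-(trimethylsilyloxy)octa-2,7-dienoate (not isolated) | C=C[C@](C)(C#C)[C@@H](C(=C)C)C(=O)/C=C(\O[Si](C)(C)C)C(=O)OC | intermediate
11 | lithium alkoxide of methyl (2Z,4R,5R,6S)-6-ethynyl-4-hydroxy-6-methyl-5-(prop-1-en-2-yl)-2-(trimethylsilyloxy)octa-2,7-dienoate (not isolated) | C=C[C@](C)(C#C)[C@@H](C(=C)C)[C@@H](O[Li])/C=C(\O[Si](C)(C)C)C(=O)OC | intermediate
12 | (5R)-5-[(1R,2S)-2-ethynyl-2-methyl-1-(prop-1-en-2-yl)but-3-en-1-yl]-3-hydroxyfuran-2(5H)-one | C=C[C@](C)(C#C)[C@@H](C(=C)C)[C@H]1OC(=O)C(O)=C1 | intermediate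
13 | (5R)-5-[(1R,2S)-2-ethynyl-2-methyl-1-(prop-1-en-2-yl)but-3-en-1-yl]-3-(methoxymethoxy)furan-2(5H)-one | C=C[C@](C)(C#C)[C@@H](C(=C)C)[C@H]1OC(=O)C(OCOC)=C1 | intermediate
14 | (3S,4R)-3-ethenyl-4-[(2R)-4-(methoxymethoxy)-5-oxo-2,5-dihydrofuran-2-yl]-3,5-dimethylhex-5-enal | C=C[C@](C)(CC=O)[C@@H](C(=C)C)[C@H]1OC(=O)C(OCOC)=C1 | intermediate
15 | samarium(III) ketyl of 14 (not isolated) | C=C[C@](C)(C[CH]O[Sm](I)I)[C@@H](C(=C)C)[C@H]1OC(=O)C(OCOC)=C1 | intermediate
16 | cyclised bis-samarium(III) alkoxide / lactone enolate (not isolated) | C=C[C@]1(C)C[C@@H](O[Sm](I)I)[C@H]2[C@H](OC(O[Sm](I)I)=C2OCOC)[C@@H]1C(=C)C | intermediate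
17 | (3aS,4R,6S,7R,7aR)-6-ethenyl-4-hydroxy-3-(methoxymethoxy)-6-methyl-7-(prop-1-en-2-yl)hexahydro-1-benzofuran-2(3H)-one (C3 epimers) | C=C[C@]1(C)C[C@@H](O)[C@H]2[C@H](OC(=O)C2OCOC)[C@@H]1C(=C)C | intermediate
18 | dilithium alkoxide / lactone enolate of 17 (not isolated) | C=C[C@]1(C)C[C@@H](O[Li])[C@H]2[C@H](OC(O[Li])=C2OCOC)[C@@H]1C(=C)C | intermediate
19 | (3S,3aS,4R,6S,7R,7aR)-6-ethenyl-4-hydroxy-3-(methoxymethoxy)-3,6-dimethyl-7-(prop-1-en-2-yl)hexahydro-1-benzofuran-2(3H)-one | C=C[C@]1(C)C[C@@H](O)[C@H]2[C@H](OC(=O)[C@@]2(C)OCOC)[C@@H]1C(=C)C | intermediate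
20 | (3S,3aS,4R,6S,7R,7aR)-6-ethenyl-3-(methoxymethoxy)-3,6-dimethyl-2-oxo-7-(prop-1-en-2-yl)octahydro-1-benzofuran-4-yl 3-methylbut-3-enoate | C=C[C@]1(C)C[C@@H](OC(=O)CC(=C)C)[C@H]2[C@H](OC(=O)[C@@]2(C)OCOC)[C@@H]1C(=C)C | intermediate
21 | (3S,3aS,4R,6S,7R,7aR)-6-ethenyl-3-hydroxy-3,6-dimethyl-2-oxo-7-(prop-1-en-2-yl)octahydro-1-benzofuran-4-yl 3-methylbut-3-enoate | C=C[C@]1(C)C[C@@H](OC(=O)CC(=C)C)[C@H]2[C@H](OC(=O)[C@@]2(C)O)[C@@H]1C(=C)C | intermediate
22 | (3S,3aS,4R,6S,7R,7aR)-3-acetoxy-6-ethenyl-3,6-dimethyl-2-oxo-7-(prop-1-en-2-yl)octahydro-1-benzofuran-4-yl 3-methylbut-3-enoate (CNP0106639.1) | C=C[C@]1(C)C[C@@H](OC(=O)CC(=C)C)[C@H]2[C@H](OC(=O)[C@@]2(C)OC(C)=O)[C@@H]1C(=C)C | target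

**Totals**
Total step count: 12. Longest linear sequence: 12 steps (1 to 22; acid 2 enters in steps 1 and 10).

**Three steps most likely to fail**

Step 2 (enantioselective Ireland–Claisen). The risks are the enolate geometry of the β,γ-unsaturated ester, a slow rearrangement and the sense of induction; if the Z(O)-enolate forms instead, the commercial (E)-isomer of 1 gives the same acid. The fallback sets out from 3 and comes back at 5. Ester 3 is turned with LiHMDS/TMSCl (THF, −78 °C) into the achiral trimethylsilyl ketene acetal F1, which rearranges on warming to the racemic trimethylsilyl ester F2. Aqueous work-up gives the racemic acid, that is 5 together with its enantiomer F3. Classical resolution by crystallising the 1-phenylethylammonium salt F4 (from whichever enantiomer of the amine gives the less soluble salt with 5), followed by acidification, returns 5.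

Step 5 (one-pot silylation, Felkin reduction, lactonisation). The risks are silylation on the wrong enol oxygen and incomplete selectivity at C6. The fallback sets out from 9 and comes back at 12, and needs no regioselective protection. NaBH4 in MeOH at −40 °C reduces both carbonyl groups (C6 again in the Felkin sense); acid work-up lactonises the diol ester to the α-hydroxy lactone F5. Dess–Martin oxidation of its secondary α-hydroxyl gives the α-keto lactone, which is the keto tautomer of 12.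

Step 8 (SmI2 ketyl–butenolide cyclisation). The risks are a sluggish addition to the donor-substituted acceptor, pinacol coupling or simple aldehyde reduction, and translactonisation by the C8 samarium alkoxide. The fallback sets out from 9 and comes back at 17, and closes the carbocycle before the lactone. Compound 9 is O-alkylated with MOMCl/i-Pr2NEt to the MOM enol ether F6, and Ru-catalysed hydration as in step 7 gives the aldehyde F7. SmI2/MeOH then reduces the much more easily reduced ene-keto-ester, and the samarium enolate closes the ring by aldol addition to the aldehyde, giving the hydroxy ketone F8 (substituents at C7 and C8 equatorial). L-Selectride attacks the ring ketone from the equatorial side, because the axial face is blocked by the axial vinyl group, and the resulting axial C6 alkoxide lactonises onto the methyl ester to give 17.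

**Further compounds**
F1 | step 2 | trimethylsilyl ketene acetal of 3, E(O) | C=C(C)/C=C(\OC/C=C(/C)C#C)O[Si](C)(C)C
F2 | step 2 | racemic trimethylsilyl (2R*,3S*)-3-ethynyl-3-methyl-2-(prop-1-en-2-yl)pent-4-enoate (one enantiomer drawn) | C=C[C@](C)(C#C)[C@@H](C(=C)C)C(=O)O[Si](C)(C)C
F3 | step 2 | (2S,3R)-3-ethynyl-3-methyl-2-(prop-1-en-2-yl)pent-4-enoic acid (enantiomer of 5) | C=C[C@@](C)(C#C)[C@H](C(=C)C)C(=O)O
F4 | step 2 | 1-phenylethylammonium (2R,3S)-3-ethynyl-3-methyl-2-(prop-1-en-2-yl)pent-4-enoate (one enantiomer of the amine, its stereocentre left unspecified in the SMILES) | C=C[C@](C)(C#C)[C@@H](C(=C)C)C(=O)[O-].CC([NH3+])c1ccccc1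
F5 | step 5 | (5S)-5-[(1R,2S)-2-ethynyl-2-methyl-1-(prop-1-en-2-yl)but-3-en-1-yl]-3-hydroxydihydrofuran-2(3H)-one (C3 epimers) | C=C[C@](C)(C#C)[C@@H](C(=C)C)[C@H]1OC(=O)C(O)C1
F6 | step 8 | methyl (2Z,5R,6S)-6-ethynyl-2-(methoxymethoxy)-6-methyl-4-oxo-5-(prop-1-en-2-yl)octa-2,7-dienoate | C=C[C@](C)(C#C)[C@@H](C(=C)C)C(=O)/C=C(\OCOC)C(=O)OC
F7 | step 8 | methyl (2Z,5R,6S)-6-ethenyl-2-(methoxymethoxy)-6-methyl-4,8-dioxo-5-(prop-1-en-2-yl)oct-2-enoate | C=C[C@](C)(CC=O)[C@@H](C(=C)C)C(=O)/C=C(\OCOC)C(=O)OC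
F8 | step 8 | methyl 2-[(1R,2R,4S,5R)-4-ethenyl-2-hydroxy-4-methyl-6-oxo-5-(prop-1-en-2-yl)cyclohexyl]-2-(methoxymethoxy)acetate (epimers at the acetate carbon) | C=C[C@]1(C)C[C@@H](O)[C@H](C(OCOC)C(=O)OC)C(=O)[C@@H]1C(=C)C
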